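**Retrosynthetic overview**

1. Locants (target): ring C1 (C=O), C2 (bears C7H2OAc), C3, C4 (CHOH), C5 (quaternary oxirane carbon, bears side-chain carbon C1′), C6 (oxirane CH). Late disconnections: C1′–OH from a C1′ ketone (hydride delivered from C4–OH); C2–C7 (Morita–Baylis–Hillman); C1′–C2′ (thioester + alkenylzinc); oxirane C6–O (C5–OH onto a C6 mesylate).
2. Key disconnection C4–C5: the array C1′(carboxyl level)–C5(O)–C4–C3=C2 is the retron of an Ireland–Claisen rearrangement. Because C2 and C5 are also tied through C1–C6, the allyl ester is a δ-lactone (oxan-2-one: carbonyl = C1′, ring O on C2, C2 carrying an E-alkenylboronate that becomes C3=C4); its silyl ketene acetal contracts to the cyclohexene.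
3. The lactone comes from 2,3,4-tri-O-benzyl-D-xylopyranose: chelation-controlled ethynyl addition (new carbinol = C2), oxidative lactonisation, alkyne hydroboration; xylose C2, C3, C4, C5 become C1, C6, C5, C1′.
4. Ring order: δ-lactone (temporary O-heterocycle, step 2) → cyclohexene (step 4) → oxirane (step 9).
5. Side chain: (E)-geranylacetone → terminal alkyne → E-alkenyl iodide (carboalumination), coupled in step 12.

Key step: step 4

Remark 1: 2,3,4-tri-O-benzyl-D-xylopyranose is assumed to be a catalogue compound (otherwise three routine steps from D-xylose: methyl glycoside, benzylation, hydrolysis).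
Remark 2: C-labels in the Why lines are the target locants given in the overview.

**Route**

Step 1
Reactants: 1 2,3,4-tri-O-benzyl-D-xylopyranose
Product: 2 (3R,4S,5S,6R)-4,5,6-tris(benzyloxy)hept-1-yne-3,7-diol
Conditions: HC≡CMgBr (5 equiv), THF/CH2Cl2, 0 °C → rt; aq NH4Cl
Reagents that add atoms: ethynylmagnesium bromide, C#C[Mg]Br
Why: Grignard addition to the open hydroxy-aldehyde form of the lactol; a Cram chelate of magnesium between the aldehyde oxygen and the 2-benzyloxy group should direct attack to the face that gives the 1,2-syn carbinol (3R), and the minor epimer is to be removed by chromatography.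

Step 2
Reactants: 2 (3R,4S,5S,6R)-4,5,6-tris(benzyloxy)hept-1-yne-3,7-diol
Product: 4 (3S,4R,5S,6R)-3,4,5-tris(benzyloxy)-6-ethynyloxan-2-one, via lactol 3 (not isolated)
Conditions: TEMPO (0.2 equiv), PhI(OAc)2 (2.5 equiv), CH2Cl2, rt
Reagents that add atoms: none
Why: TEMPO/PhI(OAc)2 oxidative lactonisation of a 1,5-diol: the primary alcohol is oxidised faster than the secondary propargylic one, the aldehyde closes to the six-membered lactol with that hydroxyl and a second oxidation gives the δ-lactone, no stereocentre being touched.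

Step 3
Reactants: 4 (3S,4R,5S,6R)-3,4,5-tris(benzyloxy)-6-ethynyloxan-2-one
Product: 5 (3S,4R,5S,6R)-3,4,5-tris(benzyloxy)-6-[(E)-2-(4,4,5,5-tetramethyl-1,3,2-dioxaborolan-2-yl)ethenyl]oxan-2-one
Conditions: HBpin (1.5 equiv), Cp2Zr(H)Cl (10 mol %), Et3N (10 mol %), CH2Cl2, 40 °C
Reagents that add atoms: pinacolborane, CC1(C)OBOC1(C)C
Why: Zirconium-catalysed syn hydroboration of the terminal alkyne places boron on the terminal carbon and should give only the E-alkenylboronate, while the lactone and benzyl ethers are inert to HBpin.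

Step 4
Reactants: 5 (3S,4R,5S,6R)-3,4,5-tris(benzyloxy)-6-[(E)-2-(4,4,5,5-tetramethyl-1,3,2-dioxaborolan-2-yl)ethenyl]oxan-2-one
Product: 8 (1R,2S,5S,6R)-1,5,6-tris(benzyloxy)-2-hydroxycyclohex-3-ene-1-carboxylic acid, via silyl ketene acetal 6 (not isolated), via silyl ester boronate 7 (not isolated)
Conditions: Me3SiCl/Et3N (premixed), LiN(iPr)2, THF, −78 °C; PhMe, 80 °C; then NaOH, 30% H2O2, THF/H2O, 0 °C; HCl to pH 3
Reagents that add atoms: hydrogen peroxide, OO
Why: LiN(iPr)2 removes the lactone α-proton in the presence of Me3SiCl so that the enolate is trapped at once as the cyclic silyl ketene acetal 6, in which C(OSi)=C5(OBn), the ring O–C2H unit and the E-CH=CH–B group make up an allyl vinyl ether; warming triggers a concerted suprafacial [3,3] shift that breaks the ring O–C2 bond, forms C4–C5 and turns the lactone carbonyl carbon into the exocyclic carboxyl carbon C1′, and alkaline H2O2 then hydrolyses the silyl ester and oxidises the secondary allylic boronate to the C4 alcohol with retention and without allylic transposition. The closest known reaction type is the Ireland–Claisen ring contraction of 6-alkenyl δ-lactone silyl ketene acetals to cyclohex-3-enecarboxylic acids. The carbocycle closes pericyclically, the lactone being contracted to the cyclohexene through a boat-like six-centre transition state that the four-atom tether C5–C6–C1–C2 enforces (a chair cannot be reached), so no ionic ring-closure constraint applies. C5 is set by chirality transfer from C2: the new bond can form only on the lactone face that carries the alkenyl group, so on the new ring the C5 benzyloxy group is cis to the C1 benzyloxy group and trans to the C6 benzyloxy group (the arrangement needed later for oxirane closure), while C4 is set by the E geometry of the alkenylboronate, which in the boat places boron (then OH) cis to the carboxyl group. The selectivity needed is O-silylation faster than β-elimination of the C6 benzyloxy group from the lithium enolate, which the internal Me3SiCl quench at −78 °C should secure, and the xylo pattern of 5 (three equatorial benzyloxy groups) already holds the alkenyl group axial as the shift requires.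

Step 5
Reactants: 8 (1R,2S,5S,6R)-1,5,6-tris(benzyloxy)-2-hydroxycyclohex-3-ene-1-carboxylic acid
Product: 10 (1S,2S,5S,6R)-1,5,6-tris(benzyloxy)-2-[(tert-butyldimethylsilyl)oxy]cyclohex-3-ene-1-carboxylic acid, via bis-silyl ester 9 (not isolated)
Conditions: t-BuMe2SiOTf (2.5 equiv), 2,6-lutidine, CH2Cl2, 0 °C; then K2CO3, MeOH/THF/H2O, rt; citric acid
Reagents that add atoms: tert-butyldimethylsilyl trifluoromethanesulfonate, CC(C)(C)[Si](C)(C)OS(=O)(=O)C(F)(F)F
Why: Silyl ether formation at the hindered C4 alcohol with the silyl triflate; the silyl ester formed alongside is cleaved by mild aqueous carbonate, which leaves the secondary silyl ether intact.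

Step 6
Reactants: 10 (1S,2S,5S,6R)-1,5,6-tris(benzyloxy)-2-[(tert-butyldimethylsilyl)oxy]cyclohex-3-ene-1-carboxylic acid
Product: 11 S-ethyl (1S,2S,5S,6R)-1,5,6-tris(benzyloxy)-2-[(tert-butyldimethylsilyl)oxy]cyclohex-3-ene-1-carbothioate
Conditions: EtSH (3 equiv), DCC, DMAP (cat), CH2Cl2, 0 °C → rt
Reagents that add atoms: ethanethiol, CCS
Why: Steglich-type thioesterification (carbodiimide activation, DMAP acyl transfer) converts the α-quaternary acid into an acyl donor that survives the next three steps and can later be coupled under neutral conditions; no stereocentre is affected.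

Step 7
Reactants: 11 S-ethyl (1S,2S,5S,6R)-1,5,6-tris(benzyloxy)-2-[(tert-butyldimethylsilyl)oxy]cyclohex-3-ene-1-carbothioate
Product: 12 S-ethyl (1S,2S,5S,6R)-2-[(tert-butyldimethylsilyl)oxy]-1,5,6-trihydroxycyclohex-3-ene-1-carbothioate
Conditions: BCl3 (6 equiv), C6HMe5 (10 equiv), CH2Cl2, −78 °C; MeOH, then H2O
Reagents that add atoms: none
Why: BCl3 debenzylation with pentamethylbenzene as a non-basic benzyl-cation scavenger cleaves the three benzyl ethers at −78 °C, conditions under which the silyl ether, the thioester and the ring alkene are expected to survive.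

Step 8
Reactants: 12 S-ethyl (1S,2S,5S,6R)-2-[(tert-butyldimethylsilyl)oxy]-1,5,6-trihydroxycyclohex-3-ene-1-carbothioate
Product: 13 S-ethyl (1S,2S,6S)-2-[(tert-butyldimethylsilyl)oxy]-1,6-dihydroxy-5-oxocyclohex-3-ene-1-carbothioate
Conditions: MnO2 (20 equiv), CH2Cl2, rt
Reagents that add atoms: none
Why: MnO2 oxidises allylic alcohols selectively, so only C1–OH (allylic to C2=C3) is converted into the ketone while the non-allylic C6–OH, the tertiary C5–OH and the silylated C4–O are untouched.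

Step 9
Reactants: 13 S-ethyl (1S,2S,6S)-2-[(tert-butyldimethylsilyl)oxy]-1,6-dihydroxy-5-oxocyclohex-3-ene-1-carbothioate
Product: 15 S-ethyl (1R,5S,6S)-5-[(tert-butyldimethylsilyl)oxy]-2-oxo-7-oxabicyclo[4.1.0]hept-3-ene-6-carbothioate, via C6 mesylate 14 (not isolated)
Conditions: MeSO2Cl (1.1 equiv), Et3N, CH2Cl2, −40 °C; then DBU, 0 °C
Reagents that add atoms: none
Why: Mesylation of the only secondary hydroxyl (C6) followed by intramolecular Williamson (SN2) closure by the trans-disposed C5 alkoxide at the ketone-activated C6 forms the oxirane with inversion at C6, so that the oxirane oxygen (the former C5 hydroxyl) ends trans to the C4 silyloxy group.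

Step 10
Reactants: 16 (5E)-6,10-dimethylundeca-5,9-dien-2-one ((E)-geranylacetone)
Product: 18 (5E)-6,10-dimethylundeca-5,9-dien-1-yne, via enol phosphate 17 (not isolated)
Conditions: LiN(iPr)2 (1.1 equiv), THF, −78 °C; ClP(O)(OEt)2; LiN(iPr)2 (2.3 equiv), −78 °C → rt
Reagents that add atoms: none
Why: Kinetic enolisation at the methyl group, O-phosphorylation and base-induced β-elimination of the enol phosphate convert the methyl ketone into the terminal alkyne without touching the E trisubstituted alkene.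

Step 11
Reactants: 18 (5E)-6,10-dimethylundeca-5,9-dien-1-yne
Product: 20 (1E,5E)-1-iodo-2,6,10-trimethylundeca-1,5,9-triene, via alkenylalane 19 (not isolated)
Conditions: Me3Al (2.5 equiv), Cp2ZrCl2 (0.25 equiv), CH2Cl2, 0 °C → rt; then I2, THF, −30 °C
Reagents that add atoms: trimethylaluminium, C[Al](C)C; iodine, II
Why: Negishi zirconium-catalysed carboalumination adds methyl and aluminium syn across the alkyne with aluminium at the terminal carbon, and iodinolysis of the alkenylalane with retention should give the E iodide.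

Step 12
Reactants: 15 S-ethyl (1R,5S,6S)-5-[(tert-butyldimethylsilyl)oxy]-2-oxo-7-oxabicyclo[4.1.0]hept-3-ene-6-carbothioate; 20 (1E,5E)-1-iodo-2,6,10-trimethylundeca-1,5,9-triene
Product: 23 (1R,5S,6S)-5-[(tert-butyldimethylsilyl)oxy]-6-[(2E,6E)-3,7,11-trimethyldodeca-2,6,10-trienoyl]-7-oxabicyclo[4.1.0]hept-3-en-2-one, via alkenyllithium 21 (not isolated), via alkenylzinc chloride 22 (not isolated)
Conditions: 20, t-BuLi (2.1 equiv), Et2O, −78 °C; ZnCl2, THF, −78 → 0 °C; then 15, PdCl2(PPh3)2 (10 mol %), THF/PhMe, rt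
Reagents that add atoms: none
Why: Fukuyama coupling: zerovalent palladium inserts into the acyl C–S bond and the alkenylzinc, made by iodine–lithium exchange and transmetalation with retention of the E geometry, transfers its alkenyl group to give the ketone, the organozinc being unreactive towards the enone, the oxirane and the silyl ether.

Step 13
Reactants: 23 (1R,5S,6S)-5-[(tert-butyldimethylsilyl)oxy]-6-[(2E,6E)-3,7,11-trimethyldodeca-2,6,10-trienoyl]-7-oxabicyclo[4.1.0]hept-3-en-2-one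
Product: 24 (1R,5S,6S)-5-[(tert-butyldimethylsilyl)oxy]-3-(hydroxymethyl)-6-[(2E,6E)-3,7,11-trimethyldodeca-2,6,10-trienoyl]-7-oxabicyclo[4.1.0]hept-3-en-2-one
Conditions: 37% aq HCHO (5 equiv), DMAP (0.5 equiv), THF, rt
Reagents that add atoms: formaldehyde, C=O
Why: Morita–Baylis–Hillman hydroxymethylation: DMAP adds reversibly to C3 of the ring enone, the resulting enolate attacks formaldehyde at C2 and loss of DMAP restores the enone, whereas the β,β-disubstituted side-chain enone does not accept the amine.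

Step 14
Reactants: 24 (1R,5S,6S)-5-[(tert-butyldimethylsilyl)oxy]-3-(hydroxymethyl)-6-[(2E,6E)-3,7,11-trimethyldodeca-2,6,10-trienoyl]-7-oxabicyclo[4.1.0]hept-3-en-2-one
Product: 25 [(1R,5S,6S)-5-[(tert-butyldimethylsilyl)oxy]-2-oxo-6-[(2E,6E)-3,7,11-trimethyldodeca-2,6,10-trienoyl]-7-oxabicyclo[4.1.0]hept-3-en-3-yl]methyl acetate
Conditions: Ac2O, pyridine, DMAP (cat), CH2Cl2, 0 °C
Reagents that add atoms: acetic anhydride, CC(=O)OC(C)=O
Why: Acylation of the only free (primary, allylic) hydroxyl with acetic anhydride under DMAP catalysis.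

Step 15
Reactants: 25 [(1R,5S,6S)-5-[(tert-butyldimethylsilyl)oxy]-2-oxo-6-[(2E,6E)-3,7,11-trimethyldodeca-2,6,10-trienoyl]-7-oxabicyclo[4.1.0]hept-3-en-3-yl]methyl acetate
Product: 26 [(1R,5S,6R)-5-hydroxy-2-oxo-6-[(2E,6E)-3,7,11-trimethyldodeca-2,6,10-trienoyl]-7-oxabicyclo[4.1.0]hept-3-en-3-yl]methyl acetate
Conditions: HF·pyridine, pyridine, THF, 0 °C → rt
Reagents that add atoms: none
Why: Fluoride-mediated cleavage of the secondary silyl ether with buffered HF·pyridine, conditions expected to leave the oxirane, the allylic acetate and the two enones intact.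

Step 16
Reactants: 26 [(1R,5S,6R)-5-hydroxy-2-oxo-6-[(2E,6E)-3,7,11-trimethyldodeca-2,6,10-trienoyl]-7-oxabicyclo[4.1.0]hept-3-en-3-yl]methyl acetate
Product: 27 [(1R,5S,6R)-5-hydroxy-6-[(1S,2E,6E)-1-hydroxy-3,7,11-trimethyldodeca-2,6,10-trien-1-yl]-2-oxo-7-oxabicyclo[4.1.0]hept-3-en-3-yl]methyl acetate
Conditions: Me4NBH(OAc)3 (5 equiv), MeCN/AcOH (1:1), −30 °C
Reagents that add atoms: none
Why: Evans–Saksena reduction: the C4 hydroxyl exchanges onto boron and delivers hydride intramolecularly through a chair-like six-membered transition state to the C1′ ketone only (the ring ketone has no β-hydroxyl and is not reduced by the triacetoxyborohydride), which should give the 1,3-anti diol and thus the (S)-carbinol.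

**Compound list**

1 | 2,3,4-tri-O-benzyl-D-xylopyranose (anomeric mixture) | OC1[C@H](OCc2ccccc2)[C@@H](OCc2ccccc2)[C@H](OCc2ccccc2)CO1 | starting material
2 | (3R,4S,5S,6R)-4,5,6-tris(benzyloxy)hept-1-yne-3,7-diol | C#C[C@@H](O)[C@H](OCc1ccccc1)[C@@H](OCc1ccccc1)[C@H](OCc1ccccc1)CO | intermediate
3 | (3S,4R,5S,6R)-3,4,5-tris(benzyloxy)-6-ethynyloxan-2-ol (lactol, either anomer) | C#C[C@@H]1[C@H](OCc2ccccc2)[C@@H](OCc2ccccc2)[C@H](OCc2ccccc2)C(O)O1 | intermediate
4 | (3S,4R,5S,6R)-3,4,5-tris(benzyloxy)-6-ethynyloxan-2-one | C#C[C@@H]1[C@H](OCc2ccccc2)[C@@H](OCc2ccccc2)[C@H](OCc2ccccc2)C(=O)O1 | intermediate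
5 | (3S,4R,5S,6R)-3,4,5-tris(benzyloxy)-6-[(E)-2-(4,4,5,5-tetramethyl-1,3,2-dioxaborolan-2-yl)ethenyl]oxan-2-one | CC1(C)OB(/C=C/[C@@H]2[C@H](OCc3ccccc3)[C@@H](OCc3ccccc3)[C@H](OCc3ccccc3)C(=O)O2)OC1(C)C | intermediate
6 | (2R,3S,4R)-3,4,5-tris(benzyloxy)-2-[(E)-2-(4,4,5,5-tetramethyl-1,3,2-dioxaborolan-2-yl)ethenyl]-6-(trimethylsilyloxy)-3,4-dihydro-2H-pyran (silyl ketene acetal of 5) | C[Si](C)(C)OC1=C(OCc2ccccc2)[C@H](OCc2ccccc2)[C@@H](OCc2ccccc2)[C@@H](/C=C/B2OC(C)(C)C(C)(C)O2)O1 | intermediate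
7 | trimethylsilyl (1R,2S,5S,6R)-1,5,6-tris(benzyloxy)-2-(4,4,5,5-tetramethyl-1,3,2-dioxaborolan-2-yl)cyclohex-3-ene-1-carboxylate | C[Si](C)(C)OC(=O)[C@]1(OCc2ccccc2)[C@H](OCc2ccccc2)[C@@H](OCc2ccccc2)C=C[C@@H]1B1OC(C)(C)C(C)(C)O1 | intermediate
8 | (1R,2S,5S,6R)-1,5,6-tris(benzyloxy)-2-hydroxycyclohex-3-ene-1-carboxylic acid | OC(=O)[C@]1(OCc2ccccc2)[C@H](OCc2ccccc2)[C@@H](OCc2ccccc2)C=C[C@@H]1O | intermediate
9 | tert-butyldimethylsilyl (1S,2S,5S,6R)-1,5,6-tris(benzyloxy)-2-[(tert-butyldimethylsilyl)oxy]cyclohex-3-ene-1-carboxylate | CC(C)(C)[Si](C)(C)OC(=O)[C@]1(OCc2ccccc2)[C@H](OCc2ccccc2)[C@@H](OCc2ccccc2)C=C[C@@H]1O[Si](C)(C)C(C)(C)C | intermediate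
10 | (1S,2S,5S,6R)-1,5,6-tris(benzyloxy)-2-[(tert-butyldimethylsilyl)oxy]cyclohex-3-ene-1-carboxylic acid | OC(=O)[C@]1(OCc2ccccc2)[C@H](OCc2ccccc2)[C@@H](OCc2ccccc2)C=C[C@@H]1O[Si](C)(C)C(C)(C)C | intermediate
11 | S-ethyl (1S,2S,5S,6R)-1,5,6-tris(benzyloxy)-2-[(tert-butyldimethylsilyl)oxy]cyclohex-3-ene-1-carbothioate | CCSC(=O)[C@]1(OCc2ccccc2)[C@H](OCc2ccccc2)[C@@H](OCc2ccccc2)C=C[C@@H]1O[Si](C)(C)C(C)(C)C | intermediate
12 | S-ethyl (1S,2S,5S,6R)-2-[(tert-butyldimethylsilyl)oxy]-1,5,6-trihydroxycyclohex-3-ene-1-carbothioate | CCSC(=O)[C@]1(O)[C@H](O)[C@@H](O)C=C[C@@H]1O[Si](C)(C)C(C)(C)C | intermediate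
13 | S-ethyl (1S,2S,6S)-2-[(tert-butyldimethylsilyl)oxy]-1,6-dihydroxy-5-oxocyclohex-3-ene-1-carbothioate | CCSC(=O)[C@]1(O)[C@H](O)C(=O)C=C[C@@H]1O[Si](C)(C)C(C)(C)C | intermediate
14 | S-ethyl (1R,2S,6S)-2-[(tert-butyldimethylsilyl)oxy]-1-hydroxy-6-(methanesulfonyloxy)-5-oxocyclohex-3-ene-1-carbothioate | CCSC(=O)[C@]1(O)[C@H](OS(C)(=O)=O)C(=O)C=C[C@@H]1O[Si](C)(C)C(C)(C)C | intermediate
15 | S-ethyl (1R,5S,6S)-5-[(tert-butyldimethylsilyl)oxy]-2-oxo-7-oxabicyclo[4.1.0]hept-3-ene-6-carbothioate | C1=C[C@H](O[Si](C)(C)C(C)(C)C)[C@@]2(C(=O)SCC)O[C@H]2C1=O | intermediate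
16 | (5E)-6,10-dimethylundeca-5,9-dien-2-one ((E)-geranylacetone) | CC(=O)CC/C=C(\C)CCC=C(C)C | starting material
17 | diethyl (5E)-6,10-dimethylundeca-1,5,9-trien-2-yl phosphate | C=C(OP(=O)(OCC)OCC)CC/C=C(\C)CCC=C(C)C | intermediate
18 | (5E)-6,10-dimethylundeca-5,9-dien-1-yne | C#CCC/C=C(\C)CCC=C(C)C | intermediate
19 | dimethyl[(1E,5E)-2,6,10-trimethylundeca-1,5,9-trien-1-yl]alumane | C[Al](C)/C=C(\C)CC/C=C(\C)CCC=C(C)C | intermediate
20 | (1E,5E)-1-iodo-2,6,10-trimethylundeca-1,5,9-triene | I/C=C(\C)CC/C=C(\C)CCC=C(C)C | intermediate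
21 | [(1E,5E)-2,6,10-trimethylundeca-1,5,9-trien-1-yl]lithium | [Li]/C=C(\C)CC/C=C(\C)CCC=C(C)C | intermediate
22 | chloro[(1E,5E)-2,6,10-trimethylundeca-1,5,9-trien-1-yl]zinc | Cl[Zn]/C=C(\C)CC/C=C(\C)CCC=C(C)C | intermediate
23 | (1R,5S,6S)-5-[(tert-butyldimethylsilyl)oxy]-6-[(2E,6E)-3,7,11-trimethyldodeca-2,6,10-trienoyl]-7-oxabicyclo[4.1.0]hept-3-en-2-one | C1=C[C@H](O[Si](C)(C)C(C)(C)C)[C@@]2(C(=O)/C=C(\C)CC/C=C(\C)CCC=C(C)C)O[C@H]2C1=O | intermediate
24 | (1R,5S,6S)-5-[(tert-butyldimethylsilyl)oxy]-3-(hydroxymethyl)-6-[(2E,6E)-3,7,11-trimethyldodeca-2,6,10-trienoyl]-7-oxabicyclo[4.1.0]hept-3-en-2-one | OCC1=C[C@H](O[Si](C)(C)C(C)(C)C)[C@@]2(C(=O)/C=C(\C)CC/C=C(\C)CCC=C(C)C)O[C@H]2C1=O | intermediate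
25 | [(1R,5S,6S)-5-[(tert-butyldimethylsilyl)oxy]-2-oxo-6-[(2E,6E)-3,7,11-trimethyldodeca-2,6,10-trienoyl]-7-oxabicyclo[4.1.0]hept-3-en-3-yl]methyl acetate | CC(=O)OCC1=C[C@H](O[Si](C)(C)C(C)(C)C)[C@@]2(C(=O)/C=C(\C)CC/C=C(\C)CCC=C(C)C)O[C@H]2C1=O | intermediate
26 | [(1R,5S,6R)-5-hydroxy-2-oxo-6-[(2E,6E)-3,7,11-trimethyldodeca-2,6,10-trienoyl]-7-oxabicyclo[4.1.0]hept-3-en-3-yl]methyl acetate | CC(=O)OCC1=C[C@H](O)[C@@]2(C(=O)/C=C(\C)CC/C=C(\C)CCC=C(C)C)O[C@H]2C1=O | intermediate
27 | [(1R,5S,6R)-5-hydroxy-6-[(1S,2E,6E)-1-hydroxy-3,7,11-trimethyldodeca-2,6,10-trien-1-yl]-2-oxo-7-oxabicyclo[4.1.0]hept-3-en-3-yl]methyl acetate (CNP0137670.2) | CC(=O)OCC1=C[C@H](O)[C@@]2([C@@H](O)/C=C(\C)CC/C=C(\C)CCC=C(C)C)O[C@H]2C1=O | target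

**Step count and risks**

Total step count: 16. Longest linear sequence: 14 steps (steps 1–9 and 12–16).

Step 4: what may go wrong is β-elimination of benzyloxide from the lithium enolate before it is silylated, or a stalled rearrangement of the crowded ketene acetal. The fallback is a neutral thermal Claisen rearrangement of a cyclic enol ether, with no enolate. Starting from 5, (i-Bu)2AlH (CH2Cl2, −78 °C) would give the lactol (3S,4R,5S,6R)-3,4,5-tris(benzyloxy)-6-[(E)-2-(4,4,5,5-tetramethyl-1,3,2-dioxaborolan-2-yl)ethenyl]oxan-2-ol F1. Mesylation and base-induced 1,2-elimination (MeSO2Cl, Et3N, then DBU) would give the cyclic enol ether (2R,3S,4R)-3,4,5-tris(benzyloxy)-2-[(E)-2-(4,4,5,5-tetramethyl-1,3,2-dioxaborolan-2-yl)ethenyl]-3,4-dihydro-2H-pyran F2. Heating F2 (o-dichlorobenzene, 180 °C) should rearrange it through the same boat-type array to the aldehyde (1R,2S,5S,6R)-1,5,6-tris(benzyloxy)-2-(4,4,5,5-tetramethyl-1,3,2-dioxaborolan-2-yl)cyclohex-3-ene-1-carbaldehyde F3. Pinnick oxidation (NaClO2, NaH2PO4, 2-methylbut-2-ene) and then NaOH/H2O2 would convert F3 into 8, where the route is rejoined.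

Step 12: what may go wrong is slow oxidative addition and transmetalation at the α-quaternary thioester, with recovery of 15 or decarbonylation of the acylpalladium species. The fallback goes through an aldehyde. Fukuyama reduction of 15 (Et3SiH, Pd/C, acetone, rt) would give the aldehyde (1R,5S,6S)-5-[(tert-butyldimethylsilyl)oxy]-2-oxo-7-oxabicyclo[4.1.0]hept-3-ene-6-carbaldehyde F4. A Nozaki–Hiyama–Kishi coupling of F4 with iodide 20 (CrCl2, NiCl2 (cat), DMSO), which addresses the aldehyde and not the enone, would give the allylic alcohol (1R,5S,6S)-5-[(tert-butyldimethylsilyl)oxy]-6-[(2E,6E)-1-hydroxy-3,7,11-trimethyldodeca-2,6,10-trien-1-yl]-7-oxabicyclo[4.1.0]hept-3-en-2-one F5 (either C1′ epimer serves). MnO2 oxidation of this allylic alcohol would return to 23.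

Step 13: what may go wrong is conjugate addition of DMAP without turnover, or base-induced degradation of the epoxy dienone in the aqueous medium. The fallback replaces the amine-catalysed aldol by halogenation and cross-coupling. α-Iodination of 23 (I2, pyridine, CH2Cl2, 0 °C) would give the iodoenone (1R,5S,6S)-5-[(tert-butyldimethylsilyl)oxy]-3-iodo-6-[(2E,6E)-3,7,11-trimethyldodeca-2,6,10-trienoyl]-7-oxabicyclo[4.1.0]hept-3-en-2-one F6. Stille coupling of F6 with Bu3SnCH2OH (Pd(PPh3)4, CuI, DMF, rt) would give 24.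

**Further compounds**

F1 | step 4 | (3S,4R,5S,6R)-3,4,5-tris(benzyloxy)-6-[(E)-2-(4,4,5,5-tetramethyl-1,3,2-dioxaborolan-2-yl)ethenyl]oxan-2-ol | CC1(C)OB(/C=C/[C@@H]2[C@H](OCc3ccccc3)[C@@H](OCc3ccccc3)[C@H](OCc3ccccc3)C(O)O2)OC1(C)C
F2 | step 4 | (2R,3S,4R)-3,4,5-tris(benzyloxy)-2-[(E)-2-(4,4,5,5-tetramethyl-1,3,2-dioxaborolan-2-yl)ethenyl]-3,4-dihydro-2H-pyran | CC1(C)OB(/C=C/[C@H]2OC=C(OCc3ccccc3)[C@H](OCc3ccccc3)[C@H]2OCc2ccccc2)OC1(C)C
F3 | step 4 | (1R,2S,5S,6R)-1,5,6-tris(benzyloxy)-2-(4,4,5,5-tetramethyl-1,3,2-dioxaborolan-2-yl)cyclohex-3-ene-1-carbaldehyde | O=C[C@]1(OCc2ccccc2)[C@H](OCc2ccccc2)[C@@H](OCc2ccccc2)C=C[C@@H]1B1OC(C)(C)C(C)(C)O1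
F4 | step 12 | (1R,5S,6S)-5-[(tert-butyldimethylsilyl)oxy]-2-oxo-7-oxabicyclo[4.1.0]hept-3-ene-6-carbaldehyde | C1=C[C@H](O[Si](C)(C)C(C)(C)C)[C@@]2(C=O)O[C@H]2C1=O
F5 | step 12 | (1R,5S,6S)-5-[(tert-butyldimethylsilyl)oxy]-6-[(2E,6E)-1-hydroxy-3,7,11-trimethyldodeca-2,6,10-trien-1-yl]-7-oxabicyclo[4.1.0]hept-3-en-2-one (C1′ epimers) | C1=C[C@H](O[Si](C)(C)C(C)(C)C)[C@@]2(C(O)/C=C(\C)CC/C=C(\C)CCC=C(C)C)O[C@H]2C1=O
F6 | step 13 | (1R,5S,6S)-5-[(tert-butyldimethylsilyl)oxy]-3-iodo-6-[(2E,6E)-3,7,11-trimethyldodeca-2,6,10-trienoyl]-7-oxabicyclo[4.1.0]hept-3-en-2-one | IC1=C[C@H](O[Si](C)(C)C(C)(C)C)[C@@]2(C(=O)/C=C(\C)CC/C=C(\C)CCC=C(C)C)O[C@H]2C1=O
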